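## Analysis of the target

1. The target is a linear C25 sesterterpenoid with a five-membered lactone at each end of an (E,E)-1,5-diene chain. Locants used here: ring B (butenolide) O–C1(=O)–C2H=C3–C25H2; carbinol C4; chain C5–C13 with C6=C7 (methyl C24) and C10=C11 (methyl C23); exocyclic C14=C15; ring A O–C22(=O)–C15–C16H2–C17H; side chain C18H=C19(C20H3)(C21H3).
2. Ring A is an α-alkylidene-γ-butyrolactone whose exocyclic C14=C15 bond is Z (C13 on the side of the C22 carbonyl). This angelate-like geometry is as a rule the less stable one and can be lost by conjugate addition–elimination or by γ-deprotonation at C13.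
3. There are two stereocentres, C17 (S) in ring A and C4 (R) next to ring B. They lie thirteen bonds apart, so neither can control the other and each needs its own reagent control.
4. The feature the route exploits: C17 is both the alkoxy carbon of ring A and an allylic carbon (C17–C18=C19). The ring bond O–C17 is therefore an allyl ester bond, and the allyl unit C17–C18–C19 ends in a carbon (C19) that carries two identical methyl groups (C20, C21).
5. Sensitive groups are that allyl ester (ionised by acid or zerovalent palladium), the Z-enoate, the butenolide (acidic C25–H, base-labile, carbinol C4 open to redox isomerisation through the dienolate), and the trisubstituted alkenes (electrophiles, radicals, singlet oxygen). Any carbonyl at C4 is β,γ-unsaturated.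
6. The difficulty is three local problems: the contra-thermodynamic Z-C14=C15 bond, the ionisable C17 stereocentre, and the C4 carbinol on the β-carbon C3 of an enoate, which must bond to another electrophilic carbon.

## Retrosynthetic reasoning

**C3–C4 (last bond), 16 ⇒ 14 + 15.** The target is cut between the butenolide β-carbon C3 and the carbinol carbon C4. Both are electrophilic in their natural form (enoate β-carbon, aldehyde carbon), so the forward step must reverse the polarity of C3; a chromium-mediated coupling of the C3–Br bond of 15 does this. Cutting here makes ring B a bought compound, needs no protecting group, and lets a chromium-bound ligand set 4R.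

**Oxidation level at C4, 14 ⇒ 13.** C4 is carried as a primary alcohol until the penultimate step, so the isomerisation-prone β,γ-unsaturated aldehyde 14 exists only briefly.

**O–C17 (key), 13 ⇒ 12.** Ring A is opened at its allyl ester bond with allylic transposition: oxygen goes to C19 as a tertiary hydroxyl and the alkene to C17=C18. This removes the ring and its only stereocentre in one cut and leaves an achiral, acyclic hydroxy acid. The Z-C14=C15 bond is not part of the reacting allyl unit. The forward reaction must close the five-membered ring at C17 and choose one face of the allyl unit.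

**Unmasking, 12 ⇒ 11.** The acid and the C4 hydroxyl are masked as 2-(trimethylsilyl)ethyl ester and carbonate, so one fluoride treatment frees both without hydroxide.

**C15–C16, 11 ⇒ 9 + 10.** The skipped diene C14=C15–C16–C17=C18 is the retron of an alkene–alkyne (Alder-ene) coupling. Cutting C15–C16 and returning the C14 hydrogen to C18 gives ynoate 9, which has no alkene geometry to control, and the bought alkenol 10. The forward reaction must bond at the ester-bearing alkyne carbon and deliver C16 and H syn, which places C13 cis to the ester, so the Z geometry follows from mechanism, not thermodynamics.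

**C12–C13 and C15–C22, 9 ⇒ 5 + 6.** The three carbons C13–C15 come from propyne 6 as a dianion linchpin: its sp3 end displaces the allylic bromide of 5 and its sp end is acylated by a chloroformate. The same chloroformate caps the C4 alkoxide.

**C12 functionalisation, 5 ⇒ 4 ⇒ 3.** C12 is the terminal E-methyl group of a geranyl unit, the site an allylic oxidation prefers; the allylic hydroxyl of 4 is then turned into bromide in the presence of the homoallylic one.

**C4–C5, 3 ⇒ 1.** One-carbon hydroxymethylation of geranyl bromide 1, which already holds C5–C12 and both E-alkenes.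

## Alternatives that were turned down

**Alternative 1:** (textbook) Cut C14=C15: Z-selective Horner–Wadsworth–Emmons olefination of aldehyde A2 with the diaryl phosphonolactone A1, then desilylation to 13.
- The Z geometry rests on kinetic control alone; with a cyclic phosphonate enolate and an enolisable aldehyde, E/Z mixtures of hard-to-separate isomers must be expected.
- A1 needs its own four to five steps, including a separate asymmetric step for C17, and its allyl ester must survive strong base.
- A2 needs a degradative sequence of about five steps from a C15 terpene.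
- The total is longer than the chosen route and leaves geometry to reagent tuning.

**Alternative 2:** Cut C15–C16 at the alkyne level: open epoxide A3 with acetylide 8 to give the homopropargylic alcohol A4, hydroxyl-directed trans-hydrostannation ([Cp*RuCl]4, Bu3SnH) to A5, then carbonylative lactonisation (zerovalent palladium, CO) to 13.
- The Z geometry is secure (tin and C13 end up cis).
- A3 is a volatile vinyl epoxide needing its own synthesis and resolution; its allylic carbon is highly cation-stabilised, so attack at the CH2 carbon is not assured.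
- The directing effect of a homopropargylic hydroxyl on tin placement is weaker than that of a propargylic one.
- Zerovalent palladium can ionise the allyl ester it has just made.
- Four operations with stoichiometric tin against three catalytic ones.

**Alternative 3:** Form C16–C17 by [2,3]-Wittig rearrangement: Morita–Baylis–Hillman adduct A6 (from A2 and methyl acrylate), its prenyl ether A7, deprotonation at the prenyl CH2, [2,3]-shift and lactonisation would give ring A in one step.
- The strong base needed is incompatible with the acrylate (conjugate addition, polymerisation).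
- In 2-substituted allyl ethers the shift tends to place C13 cis to C16, the wrong geometry.
- C17 would have to be set by 1,4-transfer of chirality through an envelope transition state with no secure exo/endo preference.
- An enantioenriched A6 from an aliphatic aldehyde is itself hard to obtain.

Key step: step 7

Remark on the chemistry: for the two ligand-controlled steps (7 and 9) the ligand antipode that leads to 17S and to 4R is assumed; which antipode that is has to be assigned once on a model substrate, and both antipodes are accessible.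

## Route

Step 1
Reactants: 1 geranyl bromide, (2E)-1-bromo-3,7-dimethylocta-2,6-diene
Product: 3 (3E)-4,8-dimethylnona-3,7-dien-1-ol (homogeraniol), via homogeranyl isopropoxysilane 2 (not isolated)
Conditions: (i-PrO)Me2SiCH2MgCl (1.3 equiv, stock solution in THF), Li2CuCl4 (3 mol%), THF, −20 → 0 °C; then KF, KHCO3, 30% H2O2, THF/MeOH, rt
Reagents that add atoms: (isopropoxydimethylsilyl)methylmagnesium chloride, CC(C)O[Si](C)(C)C[Mg]Cl; hydrogen peroxide, OO
Why: Copper-catalysed SN2 coupling of the primary allylic bromide with the silylmethyl Grignard reagent (attack at CH2 avoids a quaternary centre and keeps E-C6=C7), then Tamao oxidation of the alkoxysilane to the alcohol; the net result is nucleophilic hydroxymethylation that installs C4.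

Step 2
Reactants: 3 (3E)-4,8-dimethylnona-3,7-dien-1-ol
Product: 4 (2E,6E)-2,6-dimethylnona-2,6-diene-1,9-diol
Conditions: SeO2 (0.3 equiv), t-BuOOH (3 equiv), salicylic acid (0.1 equiv), CH2Cl2, 0 °C → rt
Reagents that add atoms: tert-butyl hydroperoxide, CC(C)(C)OO
Why: Riley-type allylic oxidation (ene reaction, then [2,3]-shift) should attack the terminal isopropylidene group at the methyl group trans to the chain and give the (E)-allylic alcohol at C12; the more hindered C6=C7 alkene reacts more slowly and the homoallylic hydroxyl is not oxidised.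

Step 3
Reactants: 4 (2E,6E)-2,6-dimethylnona-2,6-diene-1,9-diol
Product: 5 (3E,7E)-9-bromo-4,8-dimethylnona-3,7-dien-1-ol
Conditions: NBS (2.2 equiv), Me2S (2.4 equiv), CH2Cl2, −25 °C (reagent pre-formed), then 4, −25 → 0 °C
Reagents that add atoms: N-bromosuccinimide, O=C1CCC(=O)N1Br
Why: Corey–Kim-type halogenation: both hydroxyls form alkoxysulfonium salts, but only the allylic one collapses to the bromide at 0 °C, while the homoallylic one returns the alcohol on aqueous work-up; the neutral conditions leave the E-alkenes untouched.

Step 4
Reactants: 5 (3E,7E)-9-bromo-4,8-dimethylnona-3,7-dien-1-ol; 6 propyne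
Product: 9 2-(trimethylsilyl)ethyl (6E,10E)-6,10-dimethyl-13-({[2-(trimethylsilyl)ethoxy]carbonyl}oxy)trideca-6,10-dien-2-ynoate, via 1,3-dilithiopropyne 7 (not isolated), via dilithium alkoxide acetylide 8 (not isolated)
Conditions: 6 (2.4 equiv), n-BuLi (4.8 equiv), TMEDA (2.4 equiv), Et2O/hexane, −78 → 0 °C; 5 in THF, −78 → −20 °C; then ClCO2CH2CH2SiMe3 (4 equiv), −78 → 0 °C
Reagents that add atoms: 2-(trimethylsilyl)ethyl chloroformate, C[Si](C)(C)CCOC(=O)Cl
Why: 1,3-Dilithiopropyne alkylates primary allylic bromides at its sp3 carbon (SN2, forms C12–C13) and leaves the lithium acetylide, which the chloroformate C-acylates (C15–C22) while it caps the C4 alkoxide as the carbonate; one equivalent of 7 is spent on the hydroxyl proton of 5.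

Step 5
Reactants: 9 the ynoate carbonate from step 4; 10 2-methylpent-4-en-2-ol
Product: 11 2-(trimethylsilyl)ethyl (2Z,6E,10E)-2-[(2E)-4-hydroxy-4-methylpent-2-en-1-yl]-6,10-dimethyl-13-({[2-(trimethylsilyl)ethoxy]carbonyl}oxy)trideca-2,6,10-trienoate
Conditions: [CpRu(CH3CN)3]PF6 (10 mol%), 10 (2 equiv), acetone, rt
Reagents that add atoms: none
Why: Ruthenium-catalysed alkene–alkyne coupling of the Alder-ene type: oxidative cyclisation of the ynoate and the terminal alkene of 10 gives a ruthenacyclopentene with the new C15–C16 bond at the ester-bearing alkyne carbon, then β-hydride elimination from C18 and C14–H reductive elimination release the 1,4-diene. Syn delivery of C16 and H across C14≡C15 places C13 cis to the ester (Z) and the new C17=C18 bond is E; trisubstituted alkenes do not take part, and without an acidic co-ligand the catalyst should not ionise the tertiary allylic alcohol.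

Step 6
Reactants: 11 the dienoate from step 5
Product: 12 (2Z,6E,10E)-13-hydroxy-2-[(2E)-4-hydroxy-4-methylpent-2-en-1-yl]-6,10-dimethyltrideca-2,6,10-trienoic acid
Conditions: Bu4NF (3.5 equiv), THF, 0 °C → rt; aq. NH4Cl work-up at 0 °C, used at once
Reagents that add atoms: none
Why: Fluoride-induced β-elimination cleaves both 2-(trimethylsilyl)ethyl groups (ester and carbonate), which frees the acid and the C4 hydroxyl in one operation without exposing the Z-enoate to hydroxide; the cold, weakly acidic work-up avoids proton-catalysed ionisation of the tertiary allylic alcohol.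

Step 7
Reactants: 12 the hydroxy acid from step 6
Product: 13 (3Z,5S)-3-[(4E,8E)-11-hydroxy-4,8-dimethylundeca-4,8-dien-1-ylidene]-5-(2-methylprop-1-en-1-yl)oxolan-2-one
Conditions: [CpRu(CH3CN)3]PF6 (3 mol%), axially chiral 6-(2-chloronaphthalen-1-yl)-5-methylpyridine-2-carboxylic acid (3 mol%, one antipode, see remark), N,N-dimethylacetamide, 30 °C
Reagents that add atoms: none
Why: Proposed new method: the CpRu–picolinic acid complex binds the C17=C18 alkene, its carboxylic acid function hydrogen-bonds the tertiary C19 hydroxyl, and loss of water gives an η3-allyl complex of tetravalent ruthenium over C17–C18–C19; the C22 carboxylate then adds to C17 and releases divalent ruthenium, a net SN2′ displacement that moves the oxygen from C19 to C17 and the alkene from C17=C18 to C18=C19. The closest known reaction type is the enantioselective dehydrative Tsuji–Trost-type cyclisation of ω-carboxy primary (E)-allylic alcohols to γ-alkenyl-γ-butyrolactones with this catalyst class, together with palladium-catalysed asymmetric cyclisations of allylic carbonates by oxygen nucleophiles; new here are the tertiary leaving-group carbon and the trisubstituted alkene that results. Ring A closes in the 5-exo mode onto the allyl terminus C17; closure at C19 would need a seven-membered ring and a quaternary C–O bond and should not compete. C17 is the only new stereocentre and is set by the ligand, whose naphthyl–pyridine axis dictates which face of the allyl unit carries ruthenium; because C19 bears two identical methyl groups, the two diastereomeric allyl complexes can interconvert through an η1-C19 form, so a poor choice of face at ionisation can still be corrected before the C–O bond forms. The step needs regioselectivity (secured by ring size), enantioselectivity (ligand) and chemoselectivity: the C4 hydroxyl is not allylic and stays out, the C14=C15 bond is insulated from the allyl unit by the sp3 carbon C16 and keeps its Z geometry, and the low temperature should suppress both racemic proton-catalysed closure by the substrate's own acid and re-ionisation of the allyl ester product.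

Step 8
Reactants: 13 the lactone alcohol from step 7
Product: 14 (3E,7E)-4,8-dimethyl-11-[(3Z,5S)-5-(2-methylprop-1-en-1-yl)-2-oxooxolan-3-ylidene]undeca-3,7-dienal
Conditions: Dess–Martin periodinane (1.3 equiv), pyridine (3 equiv), CH2Cl2, 0 °C; used crude
Reagents that add atoms: none
Why: Dess–Martin oxidation of the primary homoallylic alcohol under pyridine buffering should give the β,γ-unsaturated aldehyde without migration of C6=C7; lactone, enoate and the allylic C17–O bond are inert to the hypervalent iodine reagent.

Step 9
Reactants: 14 the aldehyde from step 8; 15 4-bromofuran-2(5H)-one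
Product: 16 (3Z,5S)-3-[(4E,8E,11R)-11-hydroxy-4,8-dimethyl-11-(5-oxo-2,5-dihydrofuran-3-yl)undeca-4,8-dien-1-ylidene]-5-(2-methylprop-1-en-1-yl)oxolan-2-one (the target)
Conditions: CrCl2 (3 equiv), N-[2-(4-isopropyl-4,5-dihydro-1,3-oxazol-2-yl)-6-methylphenyl]methanesulfonamide (3.3 equiv, one antipode, see remark), Et3N (3.3 equiv), NiCl2 (2 mol%), 15 (1.5 equiv), THF, rt
Reagents that add atoms: none
Why: Nozaki–Hiyama–Kishi coupling: nickel activates the C3–Br bond of 15, transmetalation gives an alkenylchromium species, and its addition to the aldehyde forms C3–C4. The chromium-bound chiral sulfonamide ligand selects the aldehyde face and sets 4R under reagent control, independent of the remote C17; organochromium reagents do not add to lactones or enoates, so no protecting group is needed.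

## Compound list

1 | geranyl bromide, (2E)-1-bromo-3,7-dimethylocta-2,6-diene | CC(C)=CCC/C(C)=C/CBr | starting material
2 | [(3E)-4,8-dimethylnona-3,7-dien-1-yl](dimethyl)(propan-2-yloxy)silane | CC(C)=CCC/C(C)=C/CC[Si](C)(C)OC(C)C | intermediate (not isolated)
3 | (3E)-4,8-dimethylnona-3,7-dien-1-ol | CC(C)=CCC/C(C)=C/CCO | intermediate
4 | (2E,6E)-2,6-dimethylnona-2,6-diene-1,9-diol | OC/C(C)=C/CC/C(C)=C/CCO | intermediate
5 | (3E,7E)-9-bromo-4,8-dimethylnona-3,7-dien-1-ol | BrC/C(C)=C/CC/C(C)=C/CCO | intermediate
6 | propyne | CC#C | starting material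
7 | 1,3-dilithiopropyne | [Li]CC#C[Li] | intermediate (not isolated)
8 | lithium (3E,7E)-12-lithio-4,8-dimethyldodeca-3,7-dien-11-yn-1-olate | [Li]C#CCC/C(C)=C/CC/C(C)=C/CCO[Li] | intermediate (not isolated)
9 | 2-(trimethylsilyl)ethyl (6E,10E)-6,10-dimethyl-13-({[2-(trimethylsilyl)ethoxy]carbonyl}oxy)trideca-6,10-dien-2-ynoate | C[Si](C)(C)CCOC(=O)C#CCC/C(C)=C/CC/C(C)=C/CCOC(=O)OCC[Si](C)(C)C | intermediate
10 | 2-methylpent-4-en-2-ol | C=CCC(C)(C)O | starting material
11 | 2-(trimethylsilyl)ethyl (2Z,6E,10E)-2-[(2E)-4-hydroxy-4-methylpent-2-en-1-yl]-6,10-dimethyl-13-({[2-(trimethylsilyl)ethoxy]carbonyl}oxy)trideca-2,6,10-trienoate | C[Si](C)(C)CCOC(=O)/C(=C\CC/C(C)=C/CC/C(C)=C/CCOC(=O)OCC[Si](C)(C)C)C/C=C/C(C)(C)O | intermediate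
12 | (2Z,6E,10E)-13-hydroxy-2-[(2E)-4-hydroxy-4-methylpent-2-en-1-yl]-6,10-dimethyltrideca-2,6,10-trienoic acid | OC(=O)/C(=C\CC/C(C)=C/CC/C(C)=C/CCO)C/C=C/C(C)(C)O | intermediate
13 | (3Z,5S)-3-[(4E,8E)-11-hydroxy-4,8-dimethylundeca-4,8-dien-1-ylidene]-5-(2-methylprop-1-en-1-yl)oxolan-2-one | CC(C)=C[C@@H]1C/C(=C/CC/C(C)=C/CC/C(C)=C/CCO)C(=O)O1 | intermediate
14 | (3E,7E)-4,8-dimethyl-11-[(3Z,5S)-5-(2-methylprop-1-en-1-yl)-2-oxooxolan-3-ylidene]undeca-3,7-dienal | CC(C)=C[C@@H]1C/C(=C/CC/C(C)=C/CC/C(C)=C/CC=O)C(=O)O1 | intermediate
15 | 4-bromofuran-2(5H)-one | O=C1OCC(Br)=C1 | starting material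
16 | (3Z,5S)-3-[(4E,8E,11R)-11-hydroxy-4,8-dimethyl-11-(5-oxo-2,5-dihydrofuran-3-yl)undeca-4,8-dien-1-ylidene]-5-(2-methylprop-1-en-1-yl)oxolan-2-one | CC(C)=C[C@@H]1C/C(=C/CC/C(C)=C/CC/C(C)=C/C[C@@H](O)C2=CC(=O)OC2)C(=O)O1 | target

## Step count and risk

Total step count: 9. Longest linear sequence: 9 steps (1 → 16); 6, 10 and 15 are bought.

**Step 7 (key step, proposed new method).**
- What may go wrong: racemic closure through proton-catalysed ionisation of the tertiary allylic alcohol by the substrate's own acid; weak facial discrimination because the allyl terminus C19 carries two methyl groups, one of them forced into the anti position; loss of configuration by re-ionisation of the allyl ester product; elimination to a diene.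
- Fallback (known chemistry, sets out from 9, returns at 13): the same ruthenium-catalysed alkene–alkyne coupling is run with but-3-en-1-ol to give the primary allylic alcohol ester 2-(trimethylsilyl)ethyl (2Z,6E,10E)-2-[(2E)-4-hydroxybut-2-en-1-yl]-6,10-dimethyl-13-({[2-(trimethylsilyl)ethoxy]carbonyl}oxy)trideca-2,6,10-trienoate F1. Fluoride frees the dihydroxy acid (2Z,6E,10E)-13-hydroxy-2-[(2E)-4-hydroxybut-2-en-1-yl]-6,10-dimethyltrideca-2,6,10-trienoic acid F2. The CpRu/chiral picolinic acid cyclisation, here on its established substrate class (primary (E)-allylic alcohol, attack at the substituted terminus), gives the vinyl lactone (3Z,5S)-5-ethenyl-3-[(4E,8E)-11-hydroxy-4,8-dimethylundeca-4,8-dien-1-ylidene]oxolan-2-one F3. Cross-metathesis with 2-methylbut-2-ene (second-generation Grubbs catalyst, CH2Cl2, rt) turns the vinyl group into the 2-methylprop-1-enyl group and gives 13. The gem-dimethyl group is thus kept out of the ionising terminus at the cost of one step.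

**Step 5.**
- What may go wrong: C–C bond formation at C14 instead of C15; intramolecular cycloisomerisation that engages the C10=C11 alkene of the 1,5-enyne; slow turnover with the hindered alkenol.
- Fallback (sets out from 9, returns at 11): Pd(PPh3)4-catalysed syn-hydrostannation with Bu3SnH (tin at C15, hydrogen at C14) gives 2-(trimethylsilyl)ethyl (2E,6E,10E)-6,10-dimethyl-2-(tributylstannyl)-13-({[2-(trimethylsilyl)ethoxy]carbonyl}oxy)trideca-2,6,10-trienoate F4. Stille allylation with allyl bromide (Pd2(dba)3, AsPh3, CuI, DMF) with retention gives 2-(trimethylsilyl)ethyl (2Z,6E,10E)-6,10-dimethyl-2-(prop-2-en-1-yl)-13-({[2-(trimethylsilyl)ethoxy]carbonyl}oxy)trideca-2,6,10-trienoate F5. Cross-metathesis with 2-methylbut-3-en-2-ol (second-generation Hoveyda–Grubbs catalyst) gives 11.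

**Step 9.**
- What may go wrong: insufficient facial selectivity with an α-unbranched aldehyde; migration of C6=C7 into conjugation with the aldehyde under the Lewis-acidic chromium salts.
- Fallback (sets out from 14, returns at 16): catalytic enantioselective addition of a 3-furyltitanium reagent (3-bromofuran, n-BuLi, ClTi(OiPr)3; Ti(OiPr)4 with a chiral 3-aryl-H8-BINOL, 0 °C) gives (3Z,5S)-3-[(4E,8E,11R)-11-(furan-3-yl)-11-hydroxy-4,8-dimethylundeca-4,8-dien-1-ylidene]-5-(2-methylprop-1-en-1-yl)oxolan-2-one F6. Dearomatising photo-oxygenation with singlet oxygen and i-Pr2NEt at −78 °C gives (3Z,5S)-3-[(4E,8E,11R)-11-hydroxy-11-(2-hydroxy-5-oxo-2,5-dihydrofuran-3-yl)-4,8-dimethylundeca-4,8-dien-1-ylidene]-5-(2-methylprop-1-en-1-yl)oxolan-2-one F7. NaBH4 with CeCl3·7H2O (MeOH, −40 °C) reduces the masked aldehyde, and relactonisation gives 16.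

**Step 2.**
- What may go wrong: oxidation at other allylic positions (C8, C5, C24) and over-oxidation to the enal, both of which lower the yield of a step early in the sequence.
- Fallback (sets out from 3, returns at 4): terminal-selective epoxidation by the hypobromous acid protocol (NBS, aqueous THF, 0 °C; then K2CO3, MeOH) gives racemic (3E)-6-(3,3-dimethyloxiran-2-yl)-4-methylhex-3-en-1-ol F8. Al(OiPr)3 in toluene at reflux isomerises the epoxide to racemic (6E)-2,6-dimethylnona-1,6-diene-3,9-diol F9. Ph3SiOReO3-catalysed 1,3-transposition of the secondary allylic alcohol (Et2O, 0 °C) leads to the more substituted alkene and gives 4.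

## Further compounds

F1 | step 7 | 2-(trimethylsilyl)ethyl (2Z,6E,10E)-2-[(2E)-4-hydroxybut-2-en-1-yl]-6,10-dimethyl-13-({[2-(trimethylsilyl)ethoxy]carbonyl}oxy)trideca-2,6,10-trienoate | C[Si](C)(C)CCOC(=O)/C(=C\CC/C(C)=C/CC/C(C)=C/CCOC(=O)OCC[Si](C)(C)C)C/C=C/CO
F2 | step 7 | (2Z,6E,10E)-13-hydroxy-2-[(2E)-4-hydroxybut-2-en-1-yl]-6,10-dimethyltrideca-2,6,10-trienoic acid | OC(=O)/C(=C\CC/C(C)=C/CC/C(C)=C/CCO)C/C=C/CO
F3 | step 7 | (3Z,5S)-5-ethenyl-3-[(4E,8E)-11-hydroxy-4,8-dimethylundeca-4,8-dien-1-ylidene]oxolan-2-one | C=C[C@@H]1C/C(=C/CC/C(C)=C/CC/C(C)=C/CCO)C(=O)O1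
F4 | step 5 | 2-(trimethylsilyl)ethyl (2E,6E,10E)-6,10-dimethyl-2-(tributylstannyl)-13-({[2-(trimethylsilyl)ethoxy]carbonyl}oxy)trideca-2,6,10-trienoate | C[Si](C)(C)CCOC(=O)/C(=C\CC/C(C)=C/CC/C(C)=C/CCOC(=O)OCC[Si](C)(C)C)[Sn](CCCC)(CCCC)CCCC
F5 | step 5 | 2-(trimethylsilyl)ethyl (2Z,6E,10E)-6,10-dimethyl-2-(prop-2-en-1-yl)-13-({[2-(trimethylsilyl)ethoxy]carbonyl}oxy)trideca-2,6,10-trienoate | C[Si](C)(C)CCOC(=O)/C(=C\CC/C(C)=C/CC/C(C)=C/CCOC(=O)OCC[Si](C)(C)C)CC=C
F6 | step 9 | (3Z,5S)-3-[(4E,8E,11R)-11-(furan-3-yl)-11-hydroxy-4,8-dimethylundeca-4,8-dien-1-ylidene]-5-(2-methylprop-1-en-1-yl)oxolan-2-one | CC(C)=C[C@@H]1C/C(=C/CC/C(C)=C/CC/C(C)=C/C[C@@H](O)c2ccoc2)C(=O)O1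
F7 | step 9 | (3Z,5S)-3-[(4E,8E,11R)-11-hydroxy-11-(2-hydroxy-5-oxo-2,5-dihydrofuran-3-yl)-4,8-dimethylundeca-4,8-dien-1-ylidene]-5-(2-methylprop-1-en-1-yl)oxolan-2-one (both epimers at the hemiacetal carbon) | CC(C)=C[C@@H]1C/C(=C/CC/C(C)=C/CC/C(C)=C/C[C@@H](O)C2=CC(=O)OC2O)C(=O)O1
F8 | step 2 | (3E)-6-(3,3-dimethyloxiran-2-yl)-4-methylhex-3-en-1-ol (racemic) | CC1(C)OC1CC/C(C)=C/CCO
F9 | step 2 | (6E)-2,6-dimethylnona-1,6-diene-3,9-diol (racemic) | C=C(C)C(O)CC/C(C)=C/CCO
A1 | alternative 1 | (5S)-3-(diphenoxyphosphoryl)-5-(2-methylprop-1-en-1-yl)oxolan-2-one | CC(C)=C[C@@H]1CC(P(=O)(Oc2ccccc2)Oc2ccccc2)C(=O)O1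
A2 | alternative 1 | (4E,8E)-11-[(tert-butyldimethylsilyl)oxy]-4,8-dimethylundeca-4,8-dienal | O=CCC/C(C)=C/CC/C(C)=C/CCO[Si](C)(C)C(C)(C)C
A3 | alternative 2 | (2R)-2-(2-methylprop-1-en-1-yl)oxirane | CC(C)=C[C@@H]1CO1
A4 | alternative 2 | (4S,10E,14E)-2,10,14-trimethylheptadeca-2,10,14-trien-6-yne-4,17-diol | CC(C)=C[C@@H](O)CC#CCC/C(C)=C/CC/C(C)=C/CCO
A5 | alternative 2 | (4S,6Z,10E,14E)-2,10,14-trimethyl-6-(tributylstannyl)heptadeca-2,6,10,14-tetraene-4,17-diol | CC(C)=C[C@@H](O)C/C(=C/CC/C(C)=C/CC/C(C)=C/CCO)[Sn](CCCC)(CCCC)CCCC
A6 | alternative 3 | methyl (3S,6E,10E)-13-[(tert-butyldimethylsilyl)oxy]-3-hydroxy-6,10-dimethyl-2-methylidenetrideca-6,10-dienoate (one antipode shown) | C=C(C(=O)OC)[C@@H](O)CC/C(C)=C/CC/C(C)=C/CCO[Si](C)(C)C(C)(C)C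
A7 | alternative 3 | methyl (3S,6E,10E)-13-[(tert-butyldimethylsilyl)oxy]-6,10-dimethyl-3-[(3-methylbut-2-en-1-yl)oxy]-2-methylidenetrideca-6,10-dienoate (one antipode shown) | C=C(C(=O)OC)[C@@H](OCC=C(C)C)CC/C(C)=C/CC/C(C)=C/CCO[Si](C)(C)C(C)(C)C
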